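## Structural features

The target is a sesquiterpenoid ester: a trans-fused decalin of the eremophilane type (ring A = C1–C5 and C10, ring B = C5–C10) whose C3 oxygen is acylated by (2E,4E,6E)-5-methyldodeca-2,4,6-trienoic acid. Five stereocentres are contiguous along one edge of the bicycle: C3 (equatorial ester oxygen), C4 (equatorial methyl, trans to O3), C5 (quaternary, axial methyl, cis to the C4 methyl), C10 (hydrogen trans to the C5 methyl) and C9 (equatorial hydroxyl, cis to H10). Ring B carries an α-ketol (C9 hydroxyl, C8 ketone) cross-conjugated with a tetrasubstituted C7=C11 isopropylidene group. The fragile points are this ketol (enediol tautomerism, epimerisation at C9, oxidation to the diosphenol), C10 whenever C9 is a carbonyl, and the trienoate, which can isomerise, accept nucleophiles and has to end up on O3 and not on O9. The real difficulty is the quaternary C5 wedged between the C4 and C10 stereocentres, together with the trans ring fusion and the trans O3/C4-methyl relationship. The key step uses the fact that C3 is a carbinol bonded directly to C4, which bears a one-carbon branch. Written as an exocyclic methylene on C4, the C3–C4 bond of ring A is the retron of a vinyl metal on C5 adding to an aldehyde tethered from C10, and the resulting allylic hydroxyl then steers the reduction that creates C4.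

## Logic of the disconnections

31 ⇒ 30. No skeletal bond is cut; the C9–OH/C8=O ketol with its C7=C11 alkene is traded for the isomeric C8–OH/C9=O ketol with a C7 isopropenyl group. The target ketol is the thermodynamic member of the enediol manifold (conjugation, equatorial C9–OH), so it can be reached by equilibration. The gain is a C9 ketone, which is what the ring closure delivers. The forward step needs a base that moves the ketol faster than it enolises toward C10 and that spares the trienoate.

30 ⇒ 28. The C8–O bond is cut. Oxygen can be delivered to the C8 enolate of the C9 ketone, which removes the ketol altogether. The demand is kinetic, regioselective enolisation at the C8 methylene in the presence of the ester.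

28 ⇒ 21 + 26. The ester C–O bond is cut at a stage where O3 is the only hydroxyl, so no choice between two hydroxyls arises later. This separates the core from the side chain. The forward step must acylate a hindered equatorial alcohol without isomerising the triene.

26 ⇒ 25 ⇒ 22 + 23. The C4=C5 double bond of the side chain is cut (olefination of a methyl ketone), after ester hydrolysis. Two commercial pieces result. The demand is E geometry at the new trisubstituted alkene.

21 ⇒ 18 + 19. The C7–C11 bond is cut; C7 is β to the C9 carbonyl, so the three-carbon unit can arrive by conjugate addition. The gain is an unsubstituted ring B. The step needs the C7=C8 enone and a masked O3; the C7 configuration is irrelevant because C7 becomes trigonal.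

18 ⇒ 17 ⇒ 15. The C7=C8 unsaturation and both silyl groups are removed. The enone comes from the kinetic C8=C9 silyl enol ether by dehydrosilylation, and the same silylation protects O3. The demand is enolisation away from C10.

15 ⇒ 14. The C4–H and methyl C–H bonds are removed to reveal the C4 methylene next to the C3 carbinol. This turns the C4 stereocentre into a face-selectivity problem on an allylic alcohol. Hydrogen must arrive on the α face.

14 ⇒ 12. The C3–C4 bond is cut, opening ring A to a cyclohexanone that carries a 1-iodovinyl group on C5 and a 3-oxopropyl chain on C10. One ring and one stereocentre are removed. The forward step must add the vinyl metal to the aldehyde only, and with the C3 oxygen equatorial.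

12 ⇒ 11 ⇒ 10 ⇒ 8. No skeletal bond is cut: the aldehyde goes back to a primary alcohol, the iodide to a silane, and the alcohol to a terminal alkene. This order keeps the vinylsilane as the only alkene when iodine is introduced and delays the sensitive 1,5-keto aldehyde to the last moment.

8 ⇒ 5 + 6. The C1–C10 bond is cut (enolate allylation). The demand is a regiodefined C9=C10 enolate and entry of the electrophile anti to the bulky silylvinyl group on C5.

5 ⇒ 1 + 2. The C4–C5 bond is cut (conjugate addition of a 1-silylvinyl metal), with the enolate kept as its silyl ether. The forward step must create the quaternary C5 enantioselectively.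

## Other disconnections considered

Alternative 1: Here C5–C10 and C6–C7 are cut together, which unravels both rings to the acyclic trienone A2. Its only stereocentre, the PMB-protected C3 carbinol, comes from D-glutamic acid A1. In the forward direction the isopropenyl ketone of A2 (C5=C6) would add across the tethered 2-silyloxydiene (C7=C8–C9=C10), thermally or under Me2AlCl, to give the trans-fused bicyclic ketone A3.
- In its favour: two rings, two C–C bonds and the C5/C10 pair would arise in one step from the chiral pool. The silyl enol ether of A3 marks C8 as the future ketone with C9 open to direct oxidation. On the C8/C9 oxidation pattern this plan is better than the chosen one, which has to transpose a C9 ketone.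
- Against it: C4 emerges as a ketone between quaternary C5 and the C3 ether and still has to become the methyl-bearing stereocentre. C3 is alpha to that ketone and can epimerise under the Lewis acid. The endo/exo preference that decides trans versus cis fusion is not secure for a 1,1-disubstituted dienophile whose activating carbonyl lies in the tether. The acid-labile silyloxydiene must survive the promoter.
- Comparison: structurally both plans pass through a C4 methylene to be hydrogenated, so they are equal at C4. Mechanistically the cycloaddition sets the quaternary centre and the ring fusion under control of one remote centre, whereas the chosen plan sets C5 by catalyst control and then forms only one bond and one centre in the ring closure, which is easier to predict. In step count the two are about equal up to the bicycle, since A2 needs roughly as many operations from A1 as the six steps to 14.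

Alternative 2: The cut is C5–C6 of ring B, made by a [3,3] shift that in the reverse sense rejoins C3 to C8, so the decalin becomes the bicyclo[2.2.2]octenol A4. A4 would come from the Diels–Alder adduct of a masked o-benzoquinone with an ethylene equivalent, followed by vinyl addition. In the forward direction KH with 18-crown-6 would trigger the anionic oxy-Cope rearrangement of A4 to the enolate of the cis-fused decalone A5.
- In its favour: the route to a decalin is very short, and on step count to the bicyclic stage it is better than the chosen plan. The quaternary C5 forms stereospecifically. The C8 ketone and a C9 carbon at the ketone level (as its dimethyl ketal) are already in place, so no ketol transposition is needed, which is also better than the chosen plan. Hydroboration of the C3=C4 alkene would put the C3 hydroxyl trans to the C4 methyl.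
- Against it: the ring fusion is cis, and C10 can only be inverted after the C9 carbonyl is unmasked, with a cis/trans balance that is not clearly favourable. The facial bias of a folded cis-decalin in the hydroboration is less certain. A4 is racemic unless the first cycloaddition is made asymmetric or a resolution is added, whereas the chosen plan introduces absolute configuration catalytically in step 1.
- Comparison: mechanistically both key steps are reliable (a charge-accelerated sigmatropic shift against an organochromium addition). Structurally the chosen plan gives the trans fusion and the C3 oxygen directly.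

Alternative 3: Here C4–C5 and C1–C10 are cut, which dissects ring A into quinone A6 and the (Z)-silyloxydiene A7. In the forward direction a chiral protonated oxazaborolidine (oxazaborolidinium triflimide) would direct the cycloaddition of A7 to the methyl-bearing double bond of A6, giving the cis-fused adduct A8.
- In its favour: the step is convergent and catalytic in chirality. It would create C4, C5 and C10 and place oxygen at C3, C8 and C9 from two small achiral pieces. On convergence and on the number of steps to a functionalised bicycle it is better than the chosen plan (one step against six).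
- Against it: the endo transition state puts the C4 methyl trans to the C5 methyl and gives the cis fusion. Both C4 and C10 are therefore epimeric to the target relative to C5 and would have to be corrected by enolisation (C4 through the C3 ketone, C10 through the C9 ketone); the outcome is plausible for C4 (equatorial methyl) but not assured for C10. C6 arrives as a carbonyl that the target lacks, and removing one ketone beside the quaternary centre in the presence of two others is awkward. The C7 isopropylidene is still missing.
- Comparison: mechanistically the catalyst-controlled cycloaddition is as credible as the key step of the chosen plan. On stereochemical fit and on redox economy the chosen plan is ahead, because each centre is made in the configuration that the target has.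

Key step: step 6

Remark: α and β refer to the eremophilane skeleton drawn with the C5 methyl up (β); the enantiomer of the chiral carbene ligand in step 1 is assumed to be chosen so that C5 forms with the S configuration, the mirror-image ligand giving the antipode.

## Route

Step 1
Reactants: 1 3-methylcyclohex-2-en-1-one; 2 ethynyltrimethylsilane
Product: 5 (S)-trimethyl({3-methyl-3-[1-(trimethylsilyl)ethenyl]cyclohex-1-en-1-yl}oxy)silane, via vinylalane 3 (not isolated), via aluminium enolate 4 (not isolated)
Conditions: 2, i-Bu2AlH, hexane/THF, 55 °C; then 1, Cu(OTf)2 (5 mol %), chiral sulfonate-bearing imidazolinium salt (N-heterocyclic carbene precursor, 5 mol %), THF, 22 °C; then TMSOTf, −78 to 0 °C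
Reagents that add atoms: trimethylsilyl trifluoromethanesulfonate, C[Si](C)(C)OS(=O)(=O)C(F)(F)F
Why: Syn hydroalumination of 2 puts aluminium on the silicon-bearing carbon (3); the copper–carbene catalyst transfers this vinyl group to C5 of 1 in an asymmetric conjugate addition, the catalyst choosing the enone face and so setting the quaternary centre (S); O-silylation of 4 preserves the C9=C10 enolate regiochemistry.

Step 2
Reactants: 5 (S)-trimethyl({3-methyl-3-[1-(trimethylsilyl)ethenyl]cyclohex-1-en-1-yl}oxy)silane; 6 allyl bromide
Product: 8 (2R,3S)-3-methyl-2-(prop-2-en-1-yl)-3-[1-(trimethylsilyl)ethenyl]cyclohexan-1-one, via lithium enolate 7 (not isolated)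
Conditions: MeLi, THF, 0 °C; then 6, DMPU, −78 to 0 °C
Reagents that add atoms: none
Why: MeLi cleaves the Si–O bond and regenerates the regiodefined lithium enolate 7 (enolate alkylation); allyl bromide should enter C10 on the face away from the bulky 1-silylvinyl group of the neighbouring quaternary carbon, giving the isomer with allyl and silylvinyl trans.

Step 3
Reactants: 8 (2R,3S)-3-methyl-2-(prop-2-en-1-yl)-3-[1-(trimethylsilyl)ethenyl]cyclohexan-1-one
Product: 10 (2R,3S)-2-(3-hydroxypropyl)-3-methyl-3-[1-(trimethylsilyl)ethenyl]cyclohexan-1-one, via alkylborane 9 (not isolated)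
Conditions: 9-borabicyclo[3.3.1]nonane, THF, 0 to 23 °C; then NaBO3·4H2O, H2O, 23 °C
Reagents that add atoms: sodium perborate tetrahydrate, [Na+].[Na+].O[B-]1(O)OO[B-](O)(O)OO1
Why: Anti-Markovnikov hydroboration–oxidation; the bulky dialkylborane takes the monosubstituted alkene and leaves the hindered 1,1-disubstituted vinylsilane, and perborate oxidises the C–B bond without epimerising C10. Any ketone reduced on the way is re-oxidised in step 5.

Step 4
Reactants: 10 (2R,3S)-2-(3-hydroxypropyl)-3-methyl-3-[1-(trimethylsilyl)ethenyl]cyclohexan-1-one
Product: 11 (2R,3S)-2-(3-hydroxypropyl)-3-(1-iodoethenyl)-3-methylcyclohexan-1-one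
Conditions: N-iodosuccinimide, MeCN, 0 to 23 °C, dark
Reagents that add atoms: N-iodosuccinimide, O=C1CCC(=O)N1I
Why: Iododesilylation: the iodonium electrophile adds to the vinylsilane and the silyl group is lost, so iodine takes the place of silicon (ipso substitution); the vinylsilane is the only alkene in the molecule at this stage.

Step 5
Reactants: 11 (2R,3S)-2-(3-hydroxypropyl)-3-(1-iodoethenyl)-3-methylcyclohexan-1-one
Product: 12 (2R,3S)-3-(1-iodoethenyl)-3-methyl-2-(3-oxopropyl)cyclohexan-1-one
Conditions: Dess–Martin periodinane, NaHCO3, CH2Cl2, 0 to 23 °C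
Reagents that add atoms: none
Why: Dess–Martin oxidation of the primary alcohol under buffered, non-basic conditions, which should neither enolise C10 nor start an aldol reaction of the 1,5-keto aldehyde; 12 is used at once.

Step 6
Reactants: 12 (2R,3S)-3-(1-iodoethenyl)-3-methyl-2-(3-oxopropyl)cyclohexan-1-one
Product: 14 (4aS,6R,8aR)-6-hydroxy-4a-methyl-5-methylideneoctahydronaphthalen-1(2H)-one, via vinylchromium species 13 (not isolated)
Conditions: CrCl2 (6 equiv), NiCl2 (2 mol %), degassed DMSO (0.01 M), 23 °C
Reagents that add atoms: none
Why: CrCl2 reduces NiCl2 to zerovalent nickel, which inserts into the C4–I bond; transmetalation to trivalent chromium gives 13, whose C4 adds to the chromium-activated C3 aldehyde. The closest known reaction type is the intramolecular Nozaki–Hiyama–Kishi cyclisation of a vinyl iodide onto an aldehyde to give a cyclic allylic alcohol. Ring A closes in the 6-exo-trig mode on the carbonyl, C3–C4 being the only skeletal bond formed. The new C3 centre is controlled by the C5 and C10 centres already present: the trans, diequatorial attachment of C4 and C1 to ring B imposes a chair-like transition state. Because chromium passes from C4 to oxygen through a four-centre array, the carbonyl oxygen must lie near the plane of the vinyl group, which is the equatorial position, so the alkoxide should end up equatorial (3R, on the face opposite the axial C5 methyl). The step needs selectivity for the aldehyde over the C9 ketone; organochromium reagents add to aldehydes far faster than to ketones, and attack of C4 on C9 would require a four-membered ring. The medium is neutral, so C10 (alpha to the ketone) keeps its configuration. High dilution suppresses intermolecular coupling.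

Step 7
Reactants: 14 (4aS,6R,8aR)-6-hydroxy-4a-methyl-5-methylideneoctahydronaphthalen-1(2H)-one
Product: 15 (4aR,5R,6R,8aR)-6-hydroxy-4a,5-dimethyloctahydronaphthalen-1(2H)-one
Conditions: [Ir(cod)(PCy3)(py)]PF6 (5 mol %), H2 (1 atm), CH2Cl2, 0 to 23 °C
Reagents that add atoms: none
Why: Hydroxyl-directed hydrogenation: the cationic iridium catalyst binds the C3 hydroxyl and delivers hydrogen to the α face of the C4 methylene, which is also the face away from the axial C5 methyl. C4–H therefore becomes axial and the new methyl equatorial, trans to O3 and cis to the C5 methyl.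

Step 8
Reactants: 15 (4aR,5R,6R,8aR)-6-hydroxy-4a,5-dimethyloctahydronaphthalen-1(2H)-one
Product: 17 3α,9-bis(triethylsilyloxy)-4β,5β-dimethyl-10α-H-octal-8-ene (eremophilane numbering), via dilithium alkoxide enolate 16 (not isolated)
Conditions: LiN(i-Pr)2 (2.3 equiv), THF, −78 °C; then TESCl, Et3N, −78 to 23 °C
Reagents that add atoms: chlorotriethylsilane, CC[Si](Cl)(CC)CC
Why: Two equivalents of the amide base form the C3 alkoxide and the kinetic C8 enolate (the tertiary, hindered C10–H is left alone); TESCl silylates both oxygens, so O3 is protected and the C8=C9 enol ether is fixed in one operation.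

Step 9
Reactants: 17 3α,9-bis(triethylsilyloxy)-4β,5β-dimethyl-10α-H-octal-8-ene
Product: 18 3α-(triethylsilyloxy)-4β,5β-dimethyl-10α-H-octal-7-en-9-one (eremophilane numbering)
Conditions: Pd(OAc)2 (10 mol %), O2 (1 atm), DMSO, 40 °C
Reagents that add atoms: none
Why: Saegusa–Ito oxidation in its oxygen-driven catalytic form: the palladium enolate formed from the silyl enol ether loses a β-hydrogen from C7 and gives the C7=C8 enone; the alkyl triethylsilyl ether is inert.

Step 10
Reactants: 18 3α-(triethylsilyloxy)-4β,5β-dimethyl-10α-H-octal-7-en-9-one; 19 isopropenylmagnesium bromide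
Product: 21 3α-hydroxy-7α-isopropenyl-4β,5β-dimethyl-10α-H-decalin-9-one (eremophilane numbering), via silyl enol ether 20 (not isolated)
Conditions: CH2=C(CH3)MgBr (19), CuBr·SMe2 (20 mol %), TMSCl, THF, −78 °C; then 1 M HCl, THF/MeOH, 0 to 23 °C
Reagents that add atoms: none
Why: Copper-catalysed conjugate addition of the Grignard reagent, accelerated by TMSCl, puts the isopropenyl group on C7 on the face away from the axial C5 methyl (this centre becomes trigonal later); dilute acid then hydrolyses the silyl enol ether 20 and the labile triethylsilyl ether together.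

Step 11
Reactants: 22 (E)-non-3-en-2-one; 23 triethyl 4-phosphonocrotonate
Product: 25 ethyl (2E,4E,6E)-5-methyldodeca-2,4,6-trienoate, via lithiated phosphonate 24 (not isolated)
Conditions: 23, LiN(SiMe3)2, THF, −78 °C; then 22, −78 to 23 °C
Reagents that add atoms: none
Why: Vinylogous Horner–Wadsworth–Emmons olefination of the methyl ketone; the anion reacts at its phosphorus-bearing carbon, and the larger alkenyl residue should end up trans to the ester chain (4E) while the two existing double bonds keep their E geometry. Any 4Z isomer would be removed by chromatography.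

Step 12
Reactants: 25 ethyl (2E,4E,6E)-5-methyldodeca-2,4,6-trienoate
Product: 26 (2E,4E,6E)-5-methyldodeca-2,4,6-trienoic acid
Conditions: LiOH, THF/MeOH/H2O, 23 °C; then 1 M HCl
Reagents that add atoms: lithium hydroxide, [Li+].[OH-]
Why: Saponification of the ethyl ester under mild conditions that should leave the triene geometry untouched.

Step 13
Reactants: 21 3α-hydroxy-7α-isopropenyl-4β,5β-dimethyl-10α-H-decalin-9-one; 26 (2E,4E,6E)-5-methyldodeca-2,4,6-trienoic acid
Product: 28 7α-isopropenyl-4β,5β-dimethyl-9-oxo-10α-H-decalin-3α-yl (2E,4E,6E)-5-methyldodeca-2,4,6-trienoate (eremophilane numbering), via mixed anhydride 27 (not isolated)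
Conditions: 26, 2,4,6-trichlorobenzoyl chloride, Et3N, toluene, 23 °C; then 21, DMAP, toluene, 23 °C
Reagents that add atoms: none
Why: Yamaguchi esterification: DMAP attacks the mixed anhydride 27 at the less hindered trienoyl carbonyl, and the acylpyridinium acylates the only hydroxyl present (O3), so no choice between hydroxyls is required.

Step 14
Reactants: 28 7α-isopropenyl-4β,5β-dimethyl-9-oxo-10α-H-decalin-3α-yl (2E,4E,6E)-5-methyldodeca-2,4,6-trienoate
Product: 30 8α-hydroxy-7α-isopropenyl-4β,5β-dimethyl-9-oxo-10α-H-decalin-3α-yl (2E,4E,6E)-5-methyldodeca-2,4,6-trienoate (eremophilane numbering), via potassium enolate 29 (not isolated)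
Conditions: KN(SiMe3)2 (1.05 equiv), THF, −78 °C; then 2-(phenylsulfonyl)-3-phenyloxaziridine, −78 °C; AcOH quench
Reagents that add atoms: 2-(phenylsulfonyl)-3-phenyloxaziridine, O=S(=O)(c1ccccc1)N1OC1c1ccccc1
Why: Kinetic deprotonation by the bulky amide should occur at the C8 methylene, which is more acidic and more accessible than the vinylogous positions of the ester and than C10–H; the enolate is then hydroxylated by the N-sulfonyloxaziridine (Davis oxidation), expected on the face away from the angular methyl. The C8 configuration is immaterial.

Step 15
Reactants: 30 8α-hydroxy-7α-isopropenyl-4β,5β-dimethyl-9-oxo-10α-H-decalin-3α-yl (2E,4E,6E)-5-methyldodeca-2,4,6-trienoate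
Product: 31 (3R,4R,5R,9S,10R)-9-hydroxy-8-oxoeremophil-7(11)-en-3-yl (2E,4E,6E)-5-methyldodeca-2,4,6-trienoate
Conditions: DBU (0.5 equiv), degassed toluene, 23 to 50 °C
Reagents that add atoms: none
Why: Base-mediated α-ketol (enediol) tautomerisation moves the carbonyl to C8 and the hydroxyl to C9, after which the β,γ-alkene migrates into conjugation. The conjugated isopropylidene ketone with equatorial C9–OH (the epimer that avoids a 1,3-diaxial contact with the C5 methyl) is the thermodynamic sink, and C10, no longer alpha to a carbonyl, is then fixed.

## Compound list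

1 | 3-methylcyclohex-2-en-1-one | CC1=CC(=O)CCC1 | starting material
2 | ethynyltrimethylsilane | C#C[Si](C)(C)C | starting material
3 | diisobutyl[1-(trimethylsilyl)ethenyl]aluminium | C=C([Si](C)(C)C)[Al](CC(C)C)CC(C)C | intermediate (not isolated)
4 | diisobutylaluminium (S)-3-methyl-3-[1-(trimethylsilyl)ethenyl]cyclohex-1-en-1-olate | CC(C)C[Al](CC(C)C)OC1=C[C@@](C)(C(=C)[Si](C)(C)C)CCC1 | intermediate (not isolated)
5 | (S)-trimethyl({3-methyl-3-[1-(trimethylsilyl)ethenyl]cyclohex-1-en-1-yl}oxy)silane | C[Si](C)(C)OC1=C[C@@](C)(C(=C)[Si](C)(C)C)CCC1 | intermediate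
6 | allyl bromide (3-bromoprop-1-ene) | C=CCBr | starting material
7 | lithium (S)-3-methyl-3-[1-(trimethylsilyl)ethenyl]cyclohex-1-en-1-olate | [Li]OC1=C[C@@](C)(C(=C)[Si](C)(C)C)CCC1 | intermediate (not isolated)
8 | (2R,3S)-3-methyl-2-(prop-2-en-1-yl)-3-[1-(trimethylsilyl)ethenyl]cyclohexan-1-one | C=CC[C@H]1C(=O)CCC[C@]1(C)C(=C)[Si](C)(C)C | intermediate
9 | 9-(3-{(1R,2S)-2-methyl-6-oxo-2-[1-(trimethylsilyl)ethenyl]cyclohexyl}propyl)-9-borabicyclo[3.3.1]nonane | B1(CCC[C@H]2C(=O)CCC[C@]2(C)C(=C)[Si](C)(C)C)C2CCCC1CCC2 | intermediate (not isolated)
10 | (2R,3S)-2-(3-hydroxypropyl)-3-methyl-3-[1-(trimethylsilyl)ethenyl]cyclohexan-1-one | OCCC[C@H]1C(=O)CCC[C@]1(C)C(=C)[Si](C)(C)C | intermediate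
11 | (2R,3S)-2-(3-hydroxypropyl)-3-(1-iodoethenyl)-3-methylcyclohexan-1-one | OCCC[C@H]1C(=O)CCC[C@]1(C)C(I)=C | intermediate
12 | (2R,3S)-3-(1-iodoethenyl)-3-methyl-2-(3-oxopropyl)cyclohexan-1-one (allyl-derived chain and iodovinyl group trans) | O=CCC[C@H]1C(=O)CCC[C@]1(C)C(I)=C | intermediate
13 | dichloro{1-[(1S,2R)-1-methyl-3-oxo-2-(3-oxopropyl)cyclohexyl]ethenyl}chromium | O=CCC[C@H]1C(=O)CCC[C@]1(C)C(=C)[Cr](Cl)Cl | intermediate (not isolated)
14 | (4aS,6R,8aR)-6-hydroxy-4a-methyl-5-methylideneoctahydronaphthalen-1(2H)-one (trans-fused; 3α-hydroxy, 4-methylene, 5β-methyl, 10α-H, 9-one in eremophilane numbering) | O[C@@H]1CC[C@H]2C(=O)CCC[C@]2(C)C1=C | intermediate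
15 | (4aR,5R,6R,8aR)-6-hydroxy-4a,5-dimethyloctahydronaphthalen-1(2H)-one (3α-hydroxy-4β,5β-dimethyl-10α-H-decalin-9-one) | O[C@@H]1CC[C@H]2C(=O)CCC[C@]2(C)[C@H]1C | intermediate
16 | dilithium salt of 15 (O3 alkoxide, C8=C9 enolate) | [Li]O[C@@H]1CC[C@H]2C(O[Li])=CCC[C@]2(C)[C@H]1C | intermediate (not isolated)
17 | 3α,9-bis(triethylsilyloxy)-4β,5β-dimethyl-10α-H-octal-8-ene | CC[Si](CC)(CC)O[C@@H]1CC[C@H]2C(O[Si](CC)(CC)CC)=CCC[C@]2(C)[C@H]1C | intermediate
18 | 3α-(triethylsilyloxy)-4β,5β-dimethyl-10α-H-octal-7-en-9-one | CC[Si](CC)(CC)O[C@@H]1CC[C@H]2C(=O)C=CC[C@]2(C)[C@H]1C | intermediate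
19 | isopropenylmagnesium bromide | CC(=C)[Mg]Br | starting material
20 | 7α-isopropenyl-3α-(triethylsilyloxy)-9-(trimethylsilyloxy)-4β,5β-dimethyl-10α-H-octal-8-ene | CC[Si](CC)(CC)O[C@@H]1CC[C@H]2C(O[Si](C)(C)C)=C[C@H](C(C)=C)C[C@]2(C)[C@H]1C | intermediate (not isolated)
21 | 3α-hydroxy-7α-isopropenyl-4β,5β-dimethyl-10α-H-decalin-9-one | O[C@@H]1CC[C@H]2C(=O)C[C@H](C(C)=C)C[C@]2(C)[C@H]1C | intermediate
22 | (E)-non-3-en-2-one | CCCCC/C=C/C(C)=O | starting material
23 | triethyl 4-phosphonocrotonate (ethyl (E)-4-(diethoxyphosphoryl)but-2-enoate) | CCOC(=O)/C=C/CP(=O)(OCC)OCC | starting material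
24 | lithium salt of 23 (carbanion at the phosphorus-bearing carbon) | [Li+].CCOC(=O)/C=C/[CH-]P(=O)(OCC)OCC | intermediate (not isolated)
25 | ethyl (2E,4E,6E)-5-methyldodeca-2,4,6-trienoate | CCCCC/C=C/C(C)=C/C=C/C(=O)OCC | intermediate
26 | (2E,4E,6E)-5-methyldodeca-2,4,6-trienoic acid | CCCCC/C=C/C(C)=C/C=C/C(=O)O | intermediate
27 | (2E,4E,6E)-5-methyldodeca-2,4,6-trienoic 2,4,6-trichlorobenzoic anhydride | CCCCC/C=C/C(C)=C/C=C/C(=O)OC(=O)c1c(Cl)cc(Cl)cc1Cl | intermediate (not isolated)
28 | 7α-isopropenyl-4β,5β-dimethyl-9-oxo-10α-H-decalin-3α-yl (2E,4E,6E)-5-methyldodeca-2,4,6-trienoate | CCCCC/C=C/C(C)=C/C=C/C(=O)O[C@@H]1CC[C@H]2C(=O)C[C@H](C(C)=C)C[C@]2(C)[C@H]1C | intermediate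
29 | potassium C8=C9 enolate of 28 | CCCCC/C=C/C(C)=C/C=C/C(=O)O[C@@H]1CC[C@H]2C(O[K])=C[C@H](C(C)=C)C[C@]2(C)[C@H]1C | intermediate (not isolated)
30 | 8α-hydroxy-7α-isopropenyl-4β,5β-dimethyl-9-oxo-10α-H-decalin-3α-yl (2E,4E,6E)-5-methyldodeca-2,4,6-trienoate | CCCCC/C=C/C(C)=C/C=C/C(=O)O[C@@H]1CC[C@H]2C(=O)[C@H](O)[C@H](C(C)=C)C[C@]2(C)[C@H]1C | intermediate
31 | (3R,4R,5R,9S,10R)-9-hydroxy-8-oxoeremophil-7(11)-en-3-yl (2E,4E,6E)-5-methyldodeca-2,4,6-trienoate | CCCCC/C=C/C(C)=C/C=C/C(=O)O[C@@H]1CC[C@H]2[C@H](O)C(=O)C(=C(C)C)C[C@]2(C)[C@H]1C | target

## Step count and least certain steps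

Total: 15 steps. Longest linear sequence: 13 steps (steps 1–10 and 13–15); the side chain takes 2 steps (11 and 12).

Step 6 (key step). The most likely failure is poor facial selectivity at the aldehyde, with the chair that carries an axial alkoxide competing. The only bias is the conformational preference of the forming ring, and an equatorial C3 substituent is pressed against the developing exocyclic methylene. The fallback sets out from 12 and comes back at 14. The cyclisation is run as before and the C3-epimeric alcohol, (4aS,6S,8aR)-6-hydroxy-4a-methyl-5-methylideneoctahydronaphthalen-1(2H)-one F1, is inverted by a Mitsunobu reaction (PPh3, diisopropyl azodicarboxylate, 4-nitrobenzoic acid, THF) to the equatorial 4-nitrobenzoate of 14 F2. Methanolysis (K2CO3, MeOH, 0 °C) then gives 14, so that C3 is fixed by SN2 inversion and not in the C–C bond formation.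

Step 2. The most likely failure is attack of the allyl halide on the other enolate face, together with proton exchange between enolate and product. Both C5 substituents flank the reacting carbon, and the difference between the two faces rests only on the size of the silylvinyl group. The fallback sets out from 5 and comes back at 8. The allylation is run without regard to the ratio, and the unwanted cis isomer, (2S,3S)-3-methyl-2-(prop-2-en-1-yl)-3-[1-(trimethylsilyl)ethenyl]cyclohexan-1-one F3, is separated. F3 is equilibrated at C10 (NaOMe, MeOH, 23 °C; the centre is alpha to the ketone) and recycled, so that C10 is set by equilibration and recycling and not by kinetic face selection.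

Step 15. The most likely failure is slow enediol formation in the aprotic medium that the ester tolerates. Prolonged heating would then allow enolisation toward C10 (erosion of the trans fusion) and geometric drift of the triene. The fallback sets out from 20 (isolated by a buffered work-up) and comes back at 31, with the tautomerisation moved ahead of the esterification where a protic base can be used briefly:
- 20 is hydroxylated at C8 (MeLi, then 2-(phenylsulfonyl)-3-phenyloxaziridine, THF, −78 °C) to 8α-hydroxy-7α-isopropenyl-3α-(triethylsilyloxy)-4β,5β-dimethyl-10α-H-decalin-9-one F4.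
- K2CO3 in MeOH at 0 to 23 °C isomerises F4 to 9α-hydroxy-7-isopropylidene-3α-(triethylsilyloxy)-4β,5β-dimethyl-10α-H-decalin-8-one F5.
- HF·pyridine gives the diol (3R,4R,5R,9S,10R)-3,9-dihydroxyeremophil-7(11)-en-8-one F6.
- Esterification with 26 (via 27, one equivalent, DMAP, 0 °C) is directed to O3; the C9 hydroxyl is hydrogen-bonded to the C8 carbonyl and flanked by the ring-fusion carbon, so O3 should be acylated first. This gives 31.

Step 14. The most likely failure is competing deprotonation of, or conjugate addition to, the trienoate by the amide base, since the ester offers vinylogous acidic positions and an extended acceptor. The fallback sets out from 21 and comes back at 30, with the oxygen introduced before the ester exists. Treating 21 with KN(SiMe3)2 (2.1 equiv) and the same oxaziridine gives 3α,8α-dihydroxy-7α-isopropenyl-4β,5β-dimethyl-10α-H-decalin-9-one F7. Its equatorial C3 hydroxyl is then esterified with 26 (via 27) in preference to the axial C8 hydroxyl, which is crowded by the isopropenyl group and the carbonyl, giving 30.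

Step 11. The most likely failure is low geometric selectivity at the new trisubstituted C4=C5 bond, together with sluggish addition of the vinylogous phosphonate anion to a ketone; methyl and alkenyl differ only moderately in size. The fallback sets out from 22 and comes back at 25 by two successive two-carbon olefinations:
- Triethyl phosphonoacetate and NaH in THF give ethyl (2E,4E)-3-methylnona-2,4-dienoate F8, whose minor 2Z isomer is removed at this small stage.
- i-Bu2AlH (CH2Cl2, −78 °C) reduces F8 to (2E,4E)-3-methylnona-2,4-dien-1-ol F9.
- MnO2 oxidises F9 to (2E,4E)-3-methylnona-2,4-dienal F10.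
- A second olefination of this aldehyde with triethyl phosphonoacetate and NaH, reliably E-selective, gives 25.

## Further compounds

F1 | step 6 | (4aS,6S,8aR)-6-hydroxy-4a-methyl-5-methylideneoctahydronaphthalen-1(2H)-one (C3 epimer of 14) | O[C@H]1CC[C@H]2C(=O)CCC[C@]2(C)C1=C
F2 | step 6 | 4-nitrobenzoate of 14 (3α-ester, eremophilane numbering) | O=C(O[C@@H]1CC[C@H]2C(=O)CCC[C@]2(C)C1=C)c1ccc(cc1)[N+](=O)[O-]
F3 | step 2 | (2S,3S)-3-methyl-2-(prop-2-en-1-yl)-3-[1-(trimethylsilyl)ethenyl]cyclohexan-1-one | C=CC[C@@H]1C(=O)CCC[C@]1(C)C(=C)[Si](C)(C)C
F4 | step 15 | 8α-hydroxy-7α-isopropenyl-3α-(triethylsilyloxy)-4β,5β-dimethyl-10α-H-decalin-9-one | CC[Si](CC)(CC)O[C@@H]1CC[C@H]2C(=O)[C@H](O)[C@H](C(C)=C)C[C@]2(C)[C@H]1C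
F5 | step 15 | 9α-hydroxy-7-isopropylidene-3α-(triethylsilyloxy)-4β,5β-dimethyl-10α-H-decalin-8-one | CC[Si](CC)(CC)O[C@@H]1CC[C@H]2[C@H](O)C(=O)C(=C(C)C)C[C@]2(C)[C@H]1C
F6 | step 15 | (3R,4R,5R,9S,10R)-3,9-dihydroxyeremophil-7(11)-en-8-one | O[C@@H]1CC[C@H]2[C@H](O)C(=O)C(=C(C)C)C[C@]2(C)[C@H]1C
F7 | step 14 | 3α,8α-dihydroxy-7α-isopropenyl-4β,5β-dimethyl-10α-H-decalin-9-one | O[C@@H]1CC[C@H]2C(=O)[C@H](O)[C@H](C(C)=C)C[C@]2(C)[C@H]1C
F8 | step 11 | ethyl (2E,4E)-3-methylnona-2,4-dienoate | CCCCC/C=C/C(C)=C/C(=O)OCC
F9 | step 11 | (2E,4E)-3-methylnona-2,4-dien-1-ol | CCCCC/C=C/C(C)=C/CO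
F10 | step 11 | (2E,4E)-3-methylnona-2,4-dienal | CCCCC/C=C/C(C)=C/C=O
A1 | alternative 1 | D-glutamic acid | N[C@H](CCC(=O)O)C(=O)O
A2 | alternative 1 | (4R,7E)-4-[(4-methoxybenzyl)oxy]-2-methyl-9-[(trimethylsilyl)oxy]deca-1,7,9-trien-3-one | C=C(C)C(=O)[C@H](OCc1ccc(OC)cc1)CC/C=C/C(O[Si](C)(C)C)=C
A3 | alternative 1 | trans-fused 3-(4-methoxybenzyloxy)-5-methyl-8-(trimethylsilyloxy)octal-8-en-4-one (eremophilane numbering) | COc1ccc(CO[C@@H]2CC[C@H]3C=C(O[Si](C)(C)C)CC[C@]3(C)C2=O)cc1
A4 | alternative 2 | 3,3-dimethoxy-5,6-dimethyl-2-vinylbicyclo[2.2.2]oct-5-en-2-ol (vinyl syn to the C5=C6 bridge) | C=C[C@]1(O)C(OC)(OC)[C@H]2CC[C@@H]1C(C)=C2C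
A5 | alternative 2 | cis-fused 9,9-dimethoxy-4,5-dimethyloctal-3-en-8-one (eremophilane numbering) | CC1=CCC[C@@H]2C(OC)(OC)C(=O)CC[C@]12C
A6 | alternative 3 | 2-methoxy-5-methylcyclohexa-2,5-diene-1,4-dione | COC1=CC(=O)C(C)=CC1=O
A7 | alternative 3 | (Z)-tert-butyldimethyl(penta-1,3-dien-3-yloxy)silane | C=C/C(O[Si](C)(C)C(C)(C)C)=C/C
A8 | alternative 3 | cis-fused 3-(tert-butyldimethylsilyloxy)-8-methoxy-4,5-dimethyloctal-2,7-diene-6,9-dione (eremophilane numbering) | CC(C)(C)[Si](C)(C)OC1=CC[C@@H]2C(=O)C(OC)=CC(=O)[C@]2(C)[C@@H]1C
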